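## Structural features

- The target is a hexasubstituted benzene of the C‑trialkylated phloroglucinol type. Going round the ring, the carbons carry: the [(2S)‑2‑isopropenyl‑2,3‑dihydrobenzofuran‑5‑yl]methyl group, a free hydroxyl, a CH2, a ketal oxygen, a second CH2 and a second ketal oxygen.
- Each CH2/oxygen pair is bridged by a 3,9a‑dimethyl‑tetrahydrofuro[2,3‑b]pyran unit. Two cis‑fused bicyclic ketals are therefore annulated on the arene in an angular, head‑to‑tail way; the dihydrobenzofuran is joined only through a methylene.
- In each ketal unit three stereocentres are contiguous: the ketal carbon C9a (R), the ring‑fusion carbon C3a (R) and the methyl‑bearing C3 (R). The seventh centre, C2 of the dihydrobenzofuran (S), is isolated.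
- Fragile groups are the two aryl alkyl ketals (acid), the allylic aryl ether C2–O bond with its isopropenyl group (acid, zerovalent palladium) and the electron‑rich phenol (oxidants).
- Stereochemistry is the smaller problem. C9a must follow the cis ring fusion, and the trans C3a/C3 pair can be taken from a chiral‑pool lactone and is also the thermodynamically preferred arrangement.
- The real difficulty is regiochemical: three phloroglucinol oxygens on a fully substituted ring must be told apart, two entering ketals with a defined partner chain and one staying free beside the benzyl group.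
- The key step uses the 1,3,5‑oxygen pattern of the central ring. Its six carbons and three oxygens are those of a 4‑alkoxy‑2‑pyrone (C2–C6, with the carbonyl O, the ring O1 and the O at C4) plus the first carbon of the chain on C6, and in the pyrone the three oxygens are chemically different.

## Logic of the disconnections

**22 ⇒ 21.** The O–allyl bond on the phenol oxygen between the benzyl‑bearing and a chain‑bearing carbon is cut (in reverse, an allyl group is added). With this oxygen blocked, each chain has only one way into the angular bis‑ketal. Nothing is gained in skeleton, but the ketal regiochemistry becomes unambiguous. The forward step must free a hindered phenol without touching two ketals, the isopropenyl group or the cyclic allylic aryl ether.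

**21 ⇒ 20.** Both aryl O–C9a bonds are cut and each ketal carbon goes back to a 2‑methoxyoxolane. Ketal exchange is reversible, and the cyclic methyl ketal hides the ketone and the primary alcohol of a chain in one base‑stable group, replacing a separate silyl ether and dioxolane. Two pyran rings and both C9a centres leave the problem. The forward step needs acid mild enough for the isopropenyl dihydrobenzofuran and relies on the cis fusion to set C9a from C3a.

**20 ⇒ 18 (through 19).** The arene C–C bond between one chain‑bearing carbon and the hydroxyl carbon flanked by both chains is cut, and the freed acyl carbon is tied to the oxygen of the other outer hydroxyl as a lactone. A benzene with three similar oxygens becomes a 2‑pyrone in which they are a carbonyl oxygen, a ring oxygen and an ether oxygen. The whole substitution pattern is then written in a heterocycle that carbonyl condensations can assemble. The forward step needs an alkoxide that opens the lactone, an enolate on the first carbon of the 6‑side chain, and retention of the 4‑allyloxy group.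

**18 ⇒ 17 + 7.** The O4–allyl bond is cut. Only one oxygen of 17 is an acidic hydroxyl, so the differentiation costs a single alkylation. The demand is selectivity for O4 over C3 and over the lactone carbonyl oxygen of an ambident anion.

**17 ⇒ 16.** The lactone O1–C2 bond is cut to an open 3,5‑diketo ester. The ring is gone and a linear chain of alternating carbonyls remains. The forward step must close through oxygen, not carbon, which a non‑nucleophilic amidine base in an aprotic solvent should secure.

**16 ⇒ 15 + 14.** The bond between the benzyl‑bearing carbon and the C5 carbonyl of the chain is cut, releasing one complete side chain as an acyl donor. The forward step is the γ‑acylation of a dianion; the acceptor must not release a ketone before quench, hence an N‑methoxy‑N‑methylamide.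

**15 ⇒ 13 + 5.** The bond between the ester α‑carbon and the ketone carbon is cut, instead of the bond from that α‑carbon to the chain CH2. The first chain then enters as the enolate of the same three‑carbon acid unit that 14 carries. One building block serves both chains, and no substitution at a β‑branched primary halide is needed. The forward crossed Claisen step must avoid proton scrambling, again the job of the amide acceptor.

**14 and 13 ⇒ 12 ⇒ 11 ⇒ 10.** Functional‑group changes only: amide and ester back to aldehyde, alcohol and terminal alkene. The three carbons of the acid chain are recognised as an allyl group. The forward steps must stay non‑acidic because of the methyl ketal.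

**10 ⇒ 8 (through 9) ⇒ 6 + 7.** The C2–CH3 bond and the ketal O–CH3 bond are cut back to a lactone carbonyl, then the C3–allyl bond is cut. The stereocentre of 6 controls the new one by 1,2‑induction, so the C3/C3a pair of each ketal unit comes from the chiral pool. The demands are single addition of the methyl nucleophile and anti alkylation.

**5 ⇒ 4 ⇒ 2 + 3, and 2 ⇒ 1.** After the amide is returned to the ester, the aryl–C3 and O–C2 bonds of the dihydrofuran ring are cut together, leaving 3 as the source of the five carbons of that ring portion and a bromophenol. The forward heteroannulation must be regioselective (aryl to the unsubstituted diene terminus, oxygen to the internal allyl carbon) and enantioselective for the S centre. The bromine is placed by ortho substitution of 1.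

## Other disconnections considered

**Alternative 1:** In each tricyclic unit the C3a–C9a bond and both C–O bonds of the ketal carbon are cut; the ketal carbon with its methyl comes from an orthoacetate.
- Forward step: the bis(alkenyl) diphenol diol A1, with trimethyl orthoacetate, Me3SiOTf and Et3SiH, would give the bis‑ketal benzodioxinone A2. Each primary alcohol forms a dialkoxycarbenium ion that adds to the styrene β‑carbon in a 5‑exo cation–olefin closure; the benzylic cation is reduced by the silane, and the phenol displaces methoxide.
- In its favour: four rings, two C–C bonds and four stereocentres arise in one operation. The chains are simple hydroxy‑methylbutenyl groups, and the dioxinone both blocks the correct oxygen and carries a carbon handle for the benzyl group.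
- Against it here: a dialkoxycarbenium ion is a weak electrophile. The ortho‑hydroxystyrene can instead be protonated and simply reduced by the silane, and the free phenols compete for the orthoester. The C3a configuration rests on induction from C3 in an untested cyclisation. A2 still needs acyl substitution by an aryl nucleophile and deoxygenation of a diaryl ketone in the presence of the ketals.
- Comparison: in bonds and stereocentres formed per step, and probably in total step count, this alternative is the better of the two. The chosen plan is stronger in mechanism, since its key step belongs to a known reaction type, sets no stereocentre and carries the benzyl group in from the start.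

**Alternative 2:** The O1–C2 bond of each five‑membered oxygen ring is cut at the enol‑ether level, leading back to acetylcyclopropanes.
- Forward step: MgI2 would convert the bis(acetylcyclopropylmethyl)arene A3 into the bis(dihydrofuran) A4. Iodide opens each activated cyclopropane at its CH2 carbon and the enolate oxygen closes the ring by displacement.
- In its favour: a redox‑neutral isomerisation with no protecting group on the chains. The methyl‑bearing centre is never touched, and A4 is one acid treatment away from the bis‑ketal, with the same blocking of the third oxygen as in the chosen plan (an equal point).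
- Against it here: A3 needs two quaternary cyclopropane carbons attached through CH2 to a crowded arene, which is a long and uncertain preparation. Opening at the methyl‑bearing cyclopropane carbon would scramble the only stereocentre. C3a is created only when the enol ether is protonated; kinetic protonation anti to the methyl group would give the cis C3a/C3 isomer, so the outcome depends on later equilibration. The benzyl group must still be built from the dioxinone.
- Comparison: the alternative is better in protecting‑group economy. The chosen plan is better in stereocontrol (C3a fixed by alkylation, with thermodynamics only as a backstop) and in access to the precursor. After the key step the two are about equal in length.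

**Alternative 3:** Both aryl–O9 bonds are cut back to aryl–carbon bonds, together with O1–C9a.
- Forward step: the bis(methyleneindane) diol A5, with H2O2 and acid, would form two tertiary benzylic hydroperoxides. Aryl migration from carbon to oxygen (Hock) expands each cyclopentane to a pyran oxocarbenium ion, which the CH2OH group captures, giving the bis‑ketal core phenol A6.
- In its favour: the positions of all oxygens are fixed by a carbon skeleton, so no oxygen differentiation is needed; on this point it is better than the chosen plan. Four C–O bonds form at once and C9a follows from C3a.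
- Against it here: a phloroglucinol‑type phenol is exposed to peroxide and acid, with the risk of ring oxidation. A5, with four stereocentres on an angular tricyclic carbocycle, is a long target in itself. A6 lacks the dihydrobenzofuranylmethyl group, which would have to enter by a late C‑benzylation of a ketal‑bearing phenol, with O‑alkylation competing and an acid‑sensitive partner.
- Comparison: the alternative is better in the logic of oxygen placement. The chosen plan is better in oxidant compatibility and in step economy, because the benzyl group and both chains are assembled by three condensations.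

Key step: step 14

Remark on the chemistry: by the CIP rules the dihydrobenzofuran centre of the target is S. C2 of each 2‑methoxyoxolane unit and the enolisable carbons of 15, 16 and 19 are carried as mixtures (left undefined in the SMILES); all are erased or converge by step 15.

Abbreviations in names: DBF = (2S)‑2‑(prop‑1‑en‑2‑yl)‑2,3‑dihydro‑1‑benzofuran‑5‑yl; Ox = (3R,4R)‑2‑methoxy‑2,4‑dimethyloxolan‑3‑yl.

## Steps

Step 1
Reactants: 1 methyl 3-(4-hydroxyphenyl)propanoate
Product: 2 methyl 3-(3-bromo-4-hydroxyphenyl)propanoate
Conditions: NBS (1.0 equiv), p-TsOH·H2O (10 mol%), MeOH, 0 °C → rt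
Reagents that add atoms: N-bromosuccinimide, O=C1CCC(=O)N1Br
Why: Electrophilic aromatic bromination; the hydroxyl directs ortho because the para position carries the side chain, and one equivalent of NBS under acid catalysis should stop at the monobromide.

Step 2
Reactants: 2 methyl 3-(3-bromo-4-hydroxyphenyl)propanoate; 3 isoprene
Product: 4 methyl 3-[(2S)-2-(prop-1-en-2-yl)-2,3-dihydro-1-benzofuran-5-yl]propanoate
Conditions: Pd2(dba)3·CHCl3 (2.5 mol%), chiral sulfinamide–phosphine ligand (TY-Phos type, enantiomer giving 2S), PhONa, CH2Cl2, 40 °C, sealed tube
Reagents that add atoms: none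
Why: Enantioselective Heck/Tsuji–Trost heteroannulation: the aryl bromide adds oxidatively to zerovalent palladium, the unsubstituted vinyl end of isoprene inserts to give a π-allyl complex, and the phenoxide attacks the internal allyl carbon to close the five-membered ring. The chiral ligand controls the face of C–O bond formation and so the S centre; the ester is a spectator.

Step 3
Reactants: 4 methyl 3-[(2S)-2-(prop-1-en-2-yl)-2,3-dihydro-1-benzofuran-5-yl]propanoate
Product: 5 N-methoxy-N-methyl-3-[(2S)-2-(prop-1-en-2-yl)-2,3-dihydro-1-benzofuran-5-yl]propanamide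
Conditions: MeNHOMe·HCl, i-PrMgCl, THF, −20 → 0 °C
Reagents that add atoms: N,O-dimethylhydroxylamine hydrochloride, CNOC.Cl
Why: Weinreb amide formation by aminolysis of the methyl ester with the chloromagnesium amide; the chelated adduct and the low temperature prevent further addition, and the allylic ether is untouched.

Step 4
Reactants: 6 (R)-4-methyldihydrofuran-2(3H)-one; 7 allyl bromide
Product: 8 (3R,4R)-3-allyl-4-methyldihydrofuran-2(3H)-one
Conditions: LiN(i-Pr)2, THF, −78 °C; then 7, −78 → −40 °C
Reagents that add atoms: none
Why: Alkylation of the lithium lactone enolate; the electrophile approaches the face opposite the adjacent C4 methyl group (1,2-induction in a five-membered enolate), so the 3,4-trans lactone should predominate.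

Step 5
Reactants: 8 (3R,4R)-3-allyl-4-methyldihydrofuran-2(3H)-one
Product: 10 (3R,4R)-3-allyl-2-methoxy-2,4-dimethyloxolane, via lactol 9 (not isolated)
Conditions: MeLi (1.05 equiv), THF, −78 °C; then HCl in MeOH (1.2 equiv), −78 °C → rt; Et3N
Reagents that add atoms: methyllithium, [Li]C; methanol, CO
Why: Methyllithium adds once because the tetrahedral lithium hemiketal alkoxide is stable at −78 °C until quench; methanolic acid then converts lactol 9 through its oxocarbenium ion into the cyclic methyl ketal, which masks ketone and alcohol in one group. The 3,4-trans arrangement is the thermodynamically favoured one, so the acid cannot erode it.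

Step 6
Reactants: 10 (3R,4R)-3-allyl-2-methoxy-2,4-dimethyloxolane
Product: 11 3-[(3R,4R)-2-methoxy-2,4-dimethyloxolan-3-yl]propan-1-ol
Conditions: 9-BBN, THF, 0 °C → rt; then aq. NaOH, H2O2, 0 °C
Reagents that add atoms: hydrogen peroxide, OO
Why: Hydroboration–oxidation; 9-BBN adds anti-Markovnikov to the monosubstituted alkene and the basic peroxide work-up leaves the ketal intact.

Step 7
Reactants: 11 3-[(3R,4R)-2-methoxy-2,4-dimethyloxolan-3-yl]propan-1-ol
Product: 12 3-[(3R,4R)-2-methoxy-2,4-dimethyloxolan-3-yl]propanal
Conditions: Pr4N[RuO4] (5 mol%), N-methylmorpholine N-oxide, 4 Å MS, CH2Cl2, rt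
Reagents that add atoms: none
Why: Ley–Griffith oxidation of the primary alcohol to the aldehyde under neutral, anhydrous conditions, chosen because the methyl ketal would not tolerate acidic oxidants.

Step 8
Reactants: 12 3-[(3R,4R)-2-methoxy-2,4-dimethyloxolan-3-yl]propanal
Product: 13 methyl 3-[(3R,4R)-2-methoxy-2,4-dimethyloxolan-3-yl]propanoate
Conditions: KOH, I2, MeOH, 0 °C
Reagents that add atoms: methanol, CO
Why: Oxidative esterification: the methyl hemiacetal of the aldehyde is oxidised by hypoiodite in basic methanol (I2/KOH oxidation), so the medium stays basic, the ketal is safe and no free carboxylic acid is formed.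

Step 9
Reactants: 13 methyl 3-[(3R,4R)-2-methoxy-2,4-dimethyloxolan-3-yl]propanoate
Product: 14 N-methoxy-N-methyl-3-[(3R,4R)-2-methoxy-2,4-dimethyloxolan-3-yl]propanamide
Conditions: MeNHOMe·HCl, i-PrMgCl, THF, −20 → 0 °C
Reagents that add atoms: N,O-dimethylhydroxylamine hydrochloride, CNOC.Cl
Why: Weinreb amide formation as in step 3; part of 13 is diverted to give the acyl donor for step 11.

Step 10
Reactants: 13 methyl 3-[(3R,4R)-2-methoxy-2,4-dimethyloxolan-3-yl]propanoate; 5 N-methoxy-N-methyl-3-[(2S)-2-(prop-1-en-2-yl)-2,3-dihydro-1-benzofuran-5-yl]propanamide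
Product: 15 methyl 5-(DBF)-2-(Ox-methyl)-3-oxopentanoate
Conditions: 13, LiN(i-Pr)2 (1.05 equiv), THF, −78 °C; then 5, −78 → −10 °C; aq. NH4Cl
Reagents that add atoms: none
Why: Crossed Claisen condensation of an ester enolate with a Weinreb amide; the chelated tetrahedral adduct persists until quench, so the β-keto ester can neither protonate unreacted enolate nor be acylated again. The amide α-protons are less acidic than those of the ester, which suppresses proton scrambling; the new α-centre forms as a mixture that step 12 erases.

Step 11
Reactants: 15 methyl 5-(DBF)-2-(Ox-methyl)-3-oxopentanoate; 14 N-methoxy-N-methyl-3-[(3R,4R)-2-methoxy-2,4-dimethyloxolan-3-yl]propanamide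
Product: 16 methyl 4-(DBF-methyl)-2-(Ox-methyl)-7-(Ox)-3,5-dioxoheptanoate
Conditions: 15, LiN(i-Pr)2 (2.2 equiv), THF, −78 → 0 °C; then 14, −78 → 0 °C; aq. NH4Cl
Reagents that add atoms: none
Why: γ-Acylation of a β-keto ester dianion: the first equivalent of base removes the α-proton, the second the only other ketone α-proton set, and the more reactive terminal carbanion attacks the Weinreb amide. The chelated adduct collapses only on work-up, so the diketone product cannot quench the dianion.

Step 12
Reactants: 16 methyl 4-(DBF-methyl)-2-(Ox-methyl)-7-(Ox)-3,5-dioxoheptanoate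
Product: 17 5-(DBF-methyl)-4-hydroxy-3-(Ox-methyl)-6-[2-(Ox)ethyl]-2H-pyran-2-one
Conditions: DBU, toluene, 80 °C
Reagents that add atoms: none
Why: Base-mediated lactonisation of a 3,5-diketo ester: DBU enolises the C5 ketone towards C4 and the enol oxygen attacks the ester (6-exo-trig acyl substitution) with loss of methanol to give the 4-hydroxy-2-pyrone. The two scrambled centres become sp2.

Step 13
Reactants: 17 5-(DBF-methyl)-4-hydroxy-3-(Ox-methyl)-6-[2-(Ox)ethyl]-2H-pyran-2-one; 7 allyl bromide
Product: 18 4-(allyloxy)-5-(DBF-methyl)-3-(Ox-methyl)-6-[2-(Ox)ethyl]-2H-pyran-2-one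
Conditions: K2CO3, 7, DMF, rt
Reagents that add atoms: none
Why: O-Alkylation of the pyronate anion (a vinylogous carboxylate) in a polar aprotic solvent, which favours the 4-oxygen over C3 (a quaternary centre with loss of pyrone conjugation) and over the lactone carbonyl oxygen. This step marks the one oxygen that must stay out of the ketals.

Step 14
Reactants: 18 4-(allyloxy)-5-(DBF-methyl)-3-(Ox-methyl)-6-[2-(Ox)ethyl]-2H-pyran-2-one
Product: 20 5-(allyloxy)-4-(DBF-methyl)-2,6-bis(Ox-methyl)benzene-1,3-diol, via ring-opened allyl ester 19 (not isolated)
Conditions: NaOCH2CH=CH2 (from NaH, 4 equiv), allyl alcohol, 85 °C, argon; then aq. NH4Cl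
Reagents that add atoms: none
Why: Allyloxide adds to the lactone carbonyl C2 of 18 and opens the ring to the enolate of 19, in which the ester and the C5–C6 ketone unit remain cis on the C3=C4 enol-ether double bond. Reversible proton transfer gives a small share of the enolate on the first side-chain carbon at C6, which attacks the ester in a 6-(enolendo)-exo-trig Claisen (Dieckmann-type) closure; loss of allyloxide and tautomerisation give the phenoxide of 20, which is irreversible and draws the reversible opening, re-lactonisation and the unproductive C5 enolate through. The closest known reaction type is the base-mediated ring transformation of 4-alkoxy-6-alkyl-2-pyrones into phloroglucinol monoethers, the chemical counterpart of the triketide Claisen cyclisation. One carbocycle and one C–C bond are formed and no stereocentre is created; the existing centres lie far from any acidic position. The step needs one arene regioisomer, and this is secured because only this carbon can reach the ester through a six-membered transition state, which places the allyl ether between the benzyl group and a chain. Allyloxide in allyl alcohol replaces methoxide so that addition–elimination at C4 or ester exchange is degenerate and cannot turn the allyl ether into a methyl ether; ketals, the isopropenyl group and the dihydrobenzofuran ring are inert to alkoxide.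

Step 15
Reactants: 20 5-(allyloxy)-4-(DBF-methyl)-2,6-bis(Ox-methyl)benzene-1,3-diol
Product: 21 O-allyl ether of 22: benzene carrying in ring order DBF-methyl, O-allyl, then CH2 and O of one (3R,3aR,9aR)-3,9a-dimethyl-tetrahydrofuro[2,3-b]pyran ketal unit, then CH2 and O of a second identical unit
Conditions: PPTS (20 mol%), 5 Å MS, CH2Cl2, rt
Reagents that add atoms: none
Why: Acid-catalysed transketalisation: each 2-methoxyoxolane ionises to a cyclic oxocarbenium ion that an ortho phenol captures in a six-membered ring, and removal of methanol by the sieves drives both closures. The allyl ether leaves the chain next to it no partner but the central hydroxyl, the other chain takes the outer hydroxyl, and a mis-closure on the central oxygen is reversible. Each new C9a centre (R) follows from the obligatory cis fusion to the existing C3a centre.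

Step 16
Reactants: 21 O-allyl ether of 22
Product: 22 target phenol: benzene carrying in ring order DBF-methyl, OH, then CH2 and O of one (3R,3aR,9aR)-3,9a-dimethyl-tetrahydrofuro[2,3-b]pyran ketal unit, then CH2 and O of a second identical unit
Conditions: Pd(PPh3)4 (5 mol%), morpholine, THF, rt
Reagents that add atoms: none
Why: Tsuji–Trost deallylation: zerovalent palladium ionises the unhindered aryl allyl ether to a π-allyl complex, which morpholine traps, releasing the phenol. The ring C2–O bond of the dihydrobenzofuran is also allylic but secondary and next to a 1,1-disubstituted alkene, so its ionisation should be much slower at room temperature; the ketals are inert.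

## Compound list

1 | methyl 3-(4-hydroxyphenyl)propanoate | COC(=O)CCc1ccc(O)cc1 | starting material
2 | methyl 3-(3-bromo-4-hydroxyphenyl)propanoate | COC(=O)CCc1ccc(O)c(Br)c1 | intermediate
3 | isoprene (2-methylbuta-1,3-diene) | C=CC(C)=C | starting material
4 | methyl 3-[(2S)-2-(prop-1-en-2-yl)-2,3-dihydro-1-benzofuran-5-yl]propanoate | C=C(C)[C@@H]1Cc2cc(CCC(=O)OC)ccc2O1 | intermediate
5 | N-methoxy-N-methyl-3-[(2S)-2-(prop-1-en-2-yl)-2,3-dihydro-1-benzofuran-5-yl]propanamide | C=C(C)[C@@H]1Cc2cc(CCC(=O)N(C)OC)ccc2O1 | intermediate
6 | (R)-4-methyldihydrofuran-2(3H)-one | O=C1C[C@@H](C)CO1 | starting material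
7 | allyl bromide (3-bromoprop-1-ene) | C=CCBr | starting material
8 | (3R,4R)-3-allyl-4-methyldihydrofuran-2(3H)-one (3,4-trans) | O=C1[C@H](CC=C)[C@@H](C)CO1 | intermediate
9 | (3R,4R)-3-allyl-2,4-dimethyloxolan-2-ol (lactol, in equilibrium with the open hydroxy ketone; both C2 configurations) | CC1(O)OC[C@H](C)[C@H]1CC=C | intermediate (not isolated)
10 | (3R,4R)-3-allyl-2-methoxy-2,4-dimethyloxolane (both C2 configurations) | COC1(C)OC[C@H](C)[C@H]1CC=C | intermediate
11 | 3-[(3R,4R)-2-methoxy-2,4-dimethyloxolan-3-yl]propan-1-ol | COC1(C)OC[C@H](C)[C@H]1CCCO | intermediate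
12 | 3-[(3R,4R)-2-methoxy-2,4-dimethyloxolan-3-yl]propanal | COC1(C)OC[C@H](C)[C@H]1CCC=O | intermediate
13 | methyl 3-[(3R,4R)-2-methoxy-2,4-dimethyloxolan-3-yl]propanoate | COC1(C)OC[C@H](C)[C@H]1CCC(=O)OC | intermediate
14 | N-methoxy-N-methyl-3-[(3R,4R)-2-methoxy-2,4-dimethyloxolan-3-yl]propanamide | COC1(C)OC[C@H](C)[C@H]1CCC(=O)N(C)OC | intermediate
15 | methyl 2-{[(3R,4R)-2-methoxy-2,4-dimethyloxolan-3-yl]methyl}-3-oxo-5-[(2S)-2-(prop-1-en-2-yl)-2,3-dihydro-1-benzofuran-5-yl]pentanoate (C2 epimers) | C=C(C)[C@@H]1Cc2cc(CCC(=O)C(C[C@@H]3[C@@H](C)COC3(C)OC)C(=O)OC)ccc2O1 | intermediate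
16 | methyl 2-{[(3R,4R)-2-methoxy-2,4-dimethyloxolan-3-yl]methyl}-7-[(3R,4R)-2-methoxy-2,4-dimethyloxolan-3-yl]-3,5-dioxo-4-{[(2S)-2-(prop-1-en-2-yl)-2,3-dihydro-1-benzofuran-5-yl]methyl}heptanoate (C2/C4 epimers, keto–enol mixture) | C=C(C)[C@@H]1Cc2cc(CC(C(=O)CC[C@@H]3[C@@H](C)COC3(C)OC)C(=O)C(C[C@@H]3[C@@H](C)COC3(C)OC)C(=O)OC)ccc2O1 | intermediate
17 | 4-hydroxy-3-{[(3R,4R)-2-methoxy-2,4-dimethyloxolan-3-yl]methyl}-6-{2-[(3R,4R)-2-methoxy-2,4-dimethyloxolan-3-yl]ethyl}-5-{[(2S)-2-(prop-1-en-2-yl)-2,3-dihydro-1-benzofuran-5-yl]methyl}-2H-pyran-2-one | C=C(C)[C@@H]1Cc2cc(CC3=C(CC[C@@H]4[C@@H](C)COC4(C)OC)OC(=O)C(C[C@@H]4[C@@H](C)COC4(C)OC)=C3O)ccc2O1 | intermediate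
18 | 4-(allyloxy)-3-{[(3R,4R)-2-methoxy-2,4-dimethyloxolan-3-yl]methyl}-6-{2-[(3R,4R)-2-methoxy-2,4-dimethyloxolan-3-yl]ethyl}-5-{[(2S)-2-(prop-1-en-2-yl)-2,3-dihydro-1-benzofuran-5-yl]methyl}-2H-pyran-2-one | C=C(C)[C@@H]1Cc2cc(CC3=C(CC[C@@H]4[C@@H](C)COC4(C)OC)OC(=O)C(C[C@@H]4[C@@H](C)COC4(C)OC)=C3OCC=C)ccc2O1 | intermediate (key-step precursor)
19 | prop-2-enyl (2E)-3-(allyloxy)-2-{[(3R,4R)-2-methoxy-2,4-dimethyloxolan-3-yl]methyl}-7-[(3R,4R)-2-methoxy-2,4-dimethyloxolan-3-yl]-5-oxo-4-{[(2S)-2-(prop-1-en-2-yl)-2,3-dihydro-1-benzofuran-5-yl]methyl}hept-2-enoate (present as its enolates) | C=C(C)[C@@H]1Cc2cc(CC(C(=O)CC[C@@H]3[C@@H](C)COC3(C)OC)/C(OCC=C)=C(/C[C@@H]3[C@@H](C)COC3(C)OC)C(=O)OCC=C)ccc2O1 | intermediate (not isolated)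
20 | 5-(allyloxy)-2,6-bis{[(3R,4R)-2-methoxy-2,4-dimethyloxolan-3-yl]methyl}-4-{[(2S)-2-(prop-1-en-2-yl)-2,3-dihydro-1-benzofuran-5-yl]methyl}benzene-1,3-diol | C=C(C)[C@@H]1Cc2cc(Cc3c(OCC=C)c(C[C@@H]4[C@@H](C)COC4(C)OC)c(O)c(C[C@@H]4[C@@H](C)COC4(C)OC)c3O)ccc2O1 | intermediate (key-step product)
21 | O-allyl ether of 22 (angular bis-ketal; each unit 3R,3aR,9aR; dihydrobenzofuran 2S) | C=C(C)[C@@H]1Cc2cc(Cc3c(OCC=C)c4c(c5c3O[C@@]3(C)OC[C@H](C)[C@H]3C5)O[C@@]3(C)OC[C@H](C)[C@H]3C4)ccc2O1 | intermediate
22 | CNP0131395.1: phenol with the [(2S)-2-(prop-1-en-2-yl)-2,3-dihydro-1-benzofuran-5-yl]methyl group and two angularly fused (3R,3aR,9aR)-3,9a-dimethyl-tetrahydrofuro[2,3-b]pyran ketal units | C=C(C)[C@@H]1Cc2cc(Cc3c(O)c4c(c5c3O[C@@]3(C)OC[C@H](C)[C@H]3C5)O[C@@]3(C)OC[C@H](C)[C@H]3C4)ccc2O1 | target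

## Step count and least certain steps

Total step count: 16. Longest linear sequence: 12 steps (from 6 through steps 4–8 and 10–16 to 22).

**Step 14 (key step).** The closure may be too slow, because the productive side-chain enolate is only a minor partner of the resting C5 enolate. Slower processes could then take over: [3,3] shift of the allyl enol ether, retro-Claisen fragmentation of the opened chain, or irreversible 1,6-addition of alkoxide at C6. Fallback: set out from 18, open the lactone with sodium allyloxide at 0 °C → rt and isolate 19 after a buffered quench. Then treat 19 with LiN(SiMe3)2 (2.5 equiv) in THF at −78 → 0 °C, so that the terminal carbanion of the irreversibly formed dianion closes the ring under aprotic, kinetic conditions; the route is rejoined at 20. This fallback makes no compound outside the list (F0).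

**Step 11.** The dianion of the doubly substituted β-keto ester may form incompletely, or it may remove a proton from 14 instead of adding to it. Fallback: set out from 15, form the same dianion and add it to aldehyde 12, which is more electrophilic and already on the route. This gives methyl 5-hydroxy-3-oxo-2-(Ox-methyl)-7-(Ox)-4-(DBF-methyl)heptanoate F1; oxidise the alcohol with Dess–Martin periodinane (NaHCO3 buffer) and rejoin at 16.

**Step 10.** Addition of the ester enolate to the Weinreb amide may be slower than self-condensation of the enolate on warming. Fallback: set out from 4 and reduce it with i-Bu2AlH at −78 °C to 3-[(2S)-2-(prop-1-en-2-yl)-2,3-dihydro-1-benzofuran-5-yl]propanal F2. Add the lithium enolate of 13 in an aldol reaction to give methyl 3-hydroxy-2-(Ox-methyl)-5-(DBF)pentanoate F3, oxidise with Dess–Martin periodinane and rejoin at 15.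

**Step 2.** Enantioface control may be poor on this para-alkyl bromophenol, or diene arylation may occur without ring closure. Fallback: set out from 1 and rejoin at 4.
- Alkylate with 7 (K2CO3, acetone) to methyl 3-[4-(allyloxy)phenyl]propanoate F4.
- Carry out an aromatic Claisen rearrangement (N,N-diethylaniline, 200 °C) to methyl 3-(3-allyl-4-hydroxyphenyl)propanoate F5.
- Cross-metathesise with methyl 2-methylprop-2-enyl carbonate (second-generation Grubbs catalyst) to methyl 3-{4-hydroxy-3-[(2E)-4-(methoxycarbonyloxy)-3-methylbut-2-en-1-yl]phenyl}propanoate F6.
- Close the ring by intramolecular asymmetric allylic O-alkylation (Pd2(dba)3, Trost bisphosphine ligand of the enantiomeric series that gives the S centre).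

**Step 13.** The ambident pyronate may be alkylated at the lactone carbonyl oxygen or at C3. Fallback: set out from 17 and etherify under Mitsunobu conditions (allyl alcohol, PPh3, DIAD, THF). There the neutral hydroxypyrone acts as the acid component and is expected to react at the 4-oxygen; rejoin at 18. This fallback makes no compound outside the list (F0).

**Step 16.** Zerovalent palladium may also ionise the ring allylic C–O bond of the dihydrobenzofuran, with capture of that π-allyl complex by the amine. Fallback: set out from 21 and isomerise the allyl ether with H2-activated [Ir(cod)(PMePh2)2]PF6 in THF, a catalyst that acts on unsubstituted allyl ethers only. This gives the (E)-prop-1-enyl ether of 22, F7. Cleave the enol ether with HgCl2/HgO in aqueous acetone and rejoin at 22; no π-allyl species is involved.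

## Further compounds

F0 | step 14 | none | none
F1 | step 11 | methyl 5-hydroxy-2-{[(3R,4R)-2-methoxy-2,4-dimethyloxolan-3-yl]methyl}-7-[(3R,4R)-2-methoxy-2,4-dimethyloxolan-3-yl]-3-oxo-4-{[(2S)-2-(prop-1-en-2-yl)-2,3-dihydro-1-benzofuran-5-yl]methyl}heptanoate | C=C(C)[C@@H]1Cc2cc(CC(C(O)CC[C@@H]3[C@@H](C)COC3(C)OC)C(=O)C(C[C@@H]3[C@@H](C)COC3(C)OC)C(=O)OC)ccc2O1
F2 | step 10 | 3-[(2S)-2-(prop-1-en-2-yl)-2,3-dihydro-1-benzofuran-5-yl]propanal | C=C(C)[C@@H]1Cc2cc(CCC=O)ccc2O1
F3 | step 10 | methyl 3-hydroxy-2-{[(3R,4R)-2-methoxy-2,4-dimethyloxolan-3-yl]methyl}-5-[(2S)-2-(prop-1-en-2-yl)-2,3-dihydro-1-benzofuran-5-yl]pentanoate | C=C(C)[C@@H]1Cc2cc(CCC(O)C(C[C@@H]3[C@@H](C)COC3(C)OC)C(=O)OC)ccc2O1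
F4 | step 2 | methyl 3-[4-(allyloxy)phenyl]propanoate | COC(=O)CCc1ccc(OCC=C)cc1
F5 | step 2 | methyl 3-(3-allyl-4-hydroxyphenyl)propanoate | COC(=O)CCc1ccc(O)c(CC=C)c1
F6 | step 2 | methyl 3-{4-hydroxy-3-[(2E)-4-(methoxycarbonyloxy)-3-methylbut-2-en-1-yl]phenyl}propanoate | COC(=O)CCc1ccc(O)c(C/C=C(\C)COC(=O)OC)c1
F0 | step 13 | none | none
F7 | step 16 | (E)-prop-1-enyl ether of 22 | C=C(C)[C@@H]1Cc2cc(Cc3c(O/C=C/C)c4c(c5c3O[C@@]3(C)OC[C@H](C)[C@H]3C5)O[C@@]3(C)OC[C@H](C)[C@H]3C4)ccc2O1
A1 | alternative 1 | 5,7-dihydroxy-6,8-bis[(1E,3R)-4-hydroxy-3-methylbut-1-en-1-yl]-2,2-dimethyl-4H-1,3-benzodioxin-4-one | CC1(C)OC(=O)c2c(O1)c(/C=C/[C@@H](C)CO)c(O)c(/C=C/[C@@H](C)CO)c2O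
A2 | alternative 1 | bis-ketal benzodioxinone (2,2-dimethyl-4H-1,3-benzodioxin-4-one with the two ketal units of 22 fused at C5/C6 and C7/C8) | CC1(C)OC(=O)c2c(O1)c3c(c4c2O[C@@]5(C)OC[C@H](C)[C@H]5C4)O[C@@]6(C)OC[C@H](C)[C@H]6C3
A3 | alternative 2 | 6,8-bis{[1-acetyl-(2S)-2-methylcyclopropyl]methyl}-5,7-dihydroxy-2,2-dimethyl-4H-1,3-benzodioxin-4-one | CC1(C)OC(=O)c2c(O1)c(CC3(C(C)=O)C[C@@H]3C)c(O)c(CC3(C(C)=O)C[C@@H]3C)c2O
A4 | alternative 2 | 6,8-bis{[(4R)-2,4-dimethyl-4,5-dihydrofuran-3-yl]methyl}-5,7-dihydroxy-2,2-dimethyl-4H-1,3-benzodioxin-4-one | CC1(C)OC(=O)c2c(O1)c(CC3=C(C)OC[C@@H]3C)c(O)c(CC4=C(C)OC[C@@H]4C)c2O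
A5 | alternative 3 | (2R,7R)-2,7-bis[(2R)-1-hydroxypropan-2-yl]-1,6-dimethylidene-1,2,3,6,7,8-hexahydro-as-indacen-4-ol | c1c(O)c2c(c3c1C(=C)[C@@H]([C@@H](C)CO)C3)C(=C)[C@@H]([C@@H](C)CO)C2
A6 | alternative 3 | bis-ketal core phenol (22 without its dihydrobenzofuranylmethyl group) | c1c(O)c2c(c3c1O[C@@]4(C)OC[C@H](C)[C@H]4C3)O[C@@]5(C)OC[C@H](C)[C@H]5C2
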